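Take partner as the reagent to watch in these flasks, and begin with what was charged and read.

| flask | starting material | partner | second substrate | third substrate | remark | time |
|---|---|---|---|---|---|---|
| zeta | 0.47 M | 0.47 M | 0.094 M | 0.63 M | run made earlier |  |
| beta | 0.47 M | 0.47 M | 0.094 M | 0.47 M | run made earlier |  |
| Tuesday's | 0.47 M | 0.470 M | 0.0940 M | 0.940 M |  | 8.0 min |
| Thursday's | 0.47 M | 0.800 M | 0.300 M | 0.940 M |  | 2.5 min |

| run | time / min | target / % | starting material / % |
|---|---|---|---|
| zeta | 0.417 | 6 | 94 |
| zeta | 0.667 | 12 | 92 |
| zeta | 1.33 | 16 | 85 |
| zeta | 2.50 | 24 | 75 |
| zeta | 5.00 | 32 | 66 |
| beta | 0.417 | 7 | 92 |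
| beta | 1.33 | 15 | 85 |
| beta | 2.00 | 19 | 81 |
| beta | 3.00 | 24 | 72 |
| beta | 5.00 | 30 | 70 |

(scatter of a reading: 2 percentage points)

- the winner by amount of target, in percent of the starting material charged; "neither" if no more than 2 percentage points parts them (Tuesday's / Thursday's / neither)
- how much target is there at the end, in percent of the starting material charged: Tuesday's
- how much target is there at the end, in percent of the starting material charged: Thursday's

- the numbers in the tables scatter by 2 percentage points (one standard deviation)

Target and starting material add up to about the charge, so work with the fraction left. Define the dose D = ln(charged/left), the integrated first-order measure.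

Zeta reaches D = 0.288 by 2.50 min. The mean reading of zeta and beta reaches 0.386 by 5.00 min, so the next stretch of clock adds just 0.0980, with 68.0% of the starting material still left. Starting material isn't what gives out, then. Third substrate shows little either: at 5.00 min, zeta with 0.63 M reads 32% of target and beta with 0.47 M reads 30%, and a reading scatters by 2 percentage points.

So suspect partner. Assume that second substrate takes its own charge of partner first, mole for mole. What remains, S, is 0.376 M for zeta, beta and Tuesday's, and 0.500 M for Thursday's; call it spare partner. My rule, an assumption: at one clock and one charge of starting material, with third substrate set aside, D scales with S.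

Thursday's is read at zeta's 2.5 min, so my rule, from that one scattered zeta reading, gives D = 0.383 and target of about 31.8%. Tuesday's has zeta's S but a later clock. Let one more stretch of clock shrink by the same ratio: my estimate is D = 0.419 at 7.50 min, close to its 8.0 min, and I take target of about 34.2% for Tuesday's. I therefore pick Tuesday's, by a thin 2.4 points.

The forecast differs: it picks Thursday's, with 37% of target for Tuesday's and 54% for Thursday's, reading the runs as “a burst that consumes second substrate”.

The winner is Tuesday's: Tuesday's gives 34.2% of target and Thursday's 29.6%.

    starting material + partner → target (k = 0.390 /M/min)
    second substrate + partner → second product (k = 5.20 /M/min)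
    third substrate + partner → third product (k = 0.00450 /M/min)
    partner → decomposed reagent (k = 0.170 /min)

At its 2.5 min, Thursday's still holds 25.9% of its partner, while Tuesday's holds 6.18% at 8.0 min. Now take Tuesday's with 0.80 M of partner, read at the same 8.0 min. Its S is 0.706 M, so Tuesday's dose of 0.418 scales to 0.785, which leaves 45.6%. That neighbour flask holds 43.8% starting material and 56.2% target.

(Readings and results are simulated on assumed constants; noise was put on by code.)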